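**Easy step.** An enzyme that sits full as complex A releases target at a steady pace, so I count what stays behind.

    complex A → enzyme + target (k1 = 15.6 s⁻¹)
    complex B → enzyme + second product (k2 = 20.4 s⁻¹)
    second substrate + enzyme ⇌ complex B (K3 = 40 M⁻¹, k3 = 9.74 × 10⁵ M⁻¹ s⁻¹)
    starting material + enzyme ⇌ complex A (K4 = 1200 M⁻¹, k4 = 45800 M⁻¹ s⁻¹)
    crystals ⇌ target, rate k5*(cs5 - [target]) while solid is left; crystals form when [target] > cs5 (cs5 = 4.2 mM, k5 = 0.397 s⁻¹)

starting material 21 mM; second substrate 42.0 mM; enzyme 2.7 µM; time 6.0 min

* the target and crystals together standing at 6.0 min, as a percentage of the starting material charged
* concentration of target in solution at 6.0 min, in percent of saturation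

- for target the crystals are counted in
- as a solid, counted per litre of solution: crystals
- run time (flask): 6.0 min

**Work ratio.** If all 2.7 µM of enzyme sat as complex A for 6.0 min, it would release 15.2 mM of target. Divided by the charge of 21 mM, that gives 0.722, my work ratio: full-speed output over the charge.

**Drag.** The enzyme is not always full. Its Michaelis constant is 1.17 mM for starting material and 25.0 mM for second substrate. At the start of this flask, starting material turns over 8.15 times as fast as second substrate, so I hold [second substrate] at its charge, as a competitive inhibitor. My drag is the first constant, raised by that competitor, over the charge: 0.150. The rule works with the fraction left: the fraction gone, plus the drag times the natural logarithm of the charge over what is left, equals the work ratio. In this flask it leaves 41.1%, so I expect 58.9% as target and crystals.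

**Settings.** Time and enzyme stand in the work ratio as a product, so by hand a factor on either counts equally. Starting material divides both ratio and drag. Second substrate acts through the drag term, worth 13.3% of the charge against 58.9% for the fraction gone, so I expect it to move the answer less than time.

**Result.** The forecast gives 59% and 101.9%, holding that second substrate “stays nearly constant and acts as a steady inhibitor”. The simulation of this flask gives 59.1% and 102%, with 41% of the starting material left. Moved singly by one common factor, up or down, the settings rank by the most each shifts the share of target and crystals: time (15 points), then enzyme (15 points), then starting material (12 points), then second substrate (1.7 points).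

**Neighbour flask.** A neighbour charged with 170 mM of second substrate keeps the work ratio 0.722, but its drag rises to 0.436. The same rule then leaves 54.4% by my hand. In that neighbour, target and crystals stand at 45.9%, and 54% of its starting material is still there.

The constants are invented.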